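Count the ring per litre. A solid substrate dissolves in a closed, stirred flask; the dissolved starting material goes on to ring and, two at a time, to open dimer.

| flask | solid substrate | remark | time |
|---|---|---|---|
| blue | 0.050 M | run made earlier |  |
| red | 0.074 M | run made earlier |  |
| flask | 0.099 M |  | 6.0 min |

| run | time / min | ring / % | starting material / % |
|---|---|---|---|
| blue | 0.333 | 0 | 10.9 |
| blue | 1.00 | 1.3 | 28.6 |
| blue | 1.50 | 2.5 | 41.2 |
| blue | 2.50 | 5.4 | 58.5 |
| blue | 4.00 | 15.1 | 74.4 |
| blue | 5.00 | 20.1 | 71.5 |
| blue | 6.00 | 25.8 | 63.3 |
| red | 0.500 | 0.2 | 10.2 |
| red | 0.667 | 0.1 | 15.2 |
| red | 1.00 | 1.2 | 19.7 |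
| red | 1.50 | 0.8 | 27.4 |
| red | 2.50 | 4.6 | 38.6 |
| red | 4.00 | 10.2 | 50.6 |
| red | 6.00 | 18.3 | 57.2 |

(standard deviation of a reading: 0.5 percentage points)

- in percentages every species weighs as the solid substrate in it: one open dimer counts as two
- as a solid, counted per litre of solution: solid substrate
- steps that have been proposed: 2 starting material -> open dimer; solid substrate <-> starting material; starting material -> ring
- at the start none of the solid substrate is in solution
- starting material means what is dissolved; the solid is not counted in it

- Wednesday's: doubling the solubility of the solid substrate, all else as stated
- Saturday's: doubling the dissolution coefficient of the solid substrate, all else as stated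

1. how much ring there is at 6.0 min, in percent of the solid substrate charged
2. concentration of starting material in solution at 40 s, in percent of saturation
3. the change that raises the amount of ring at 6.0 min, in percent of the solid substrate charged most ("none" if none brings more than 2 percentage points) (Wednesday's / Saturday's / none)
4. amount of ring at 6.0 min, in percent of the solid substrate charged, after Wednesday's

The blue and red runs seem to contradict each other. Red is charged with 0.074 M against blue's 0.050 M, yet at 6.00 min red shows 18.3 % ring against blue's 25.8 %.

The percentages have different denominators. At 2.50 min, [starting material] reads 0.0292 M in blue and 0.0286 M in red, so at that time the solution does not show how much solid was charged. Later blue's starting material falls, from 74.4 % at 4.00 min to 63.3 % at 6.00 min, while red's still rises, from 50.6 % at 4.00 min to 57.2 % at 6.00 min.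

I therefore carry [ring] at a given time, the same at this temperature and volume for charges that keep solid until then: red's reading gives 0.0135 M. Red's starting material is still rising at its last reading, so I take red to keep solid until 6.00 min, and the new flask, charged with 0.0250 M more, to keep solid that long too. I reckon 13.7 % of its charge.

The forecast says 13.7 %, 13.5 % of saturation at 40 s, and Wednesday's as the best change, giving 24.4 %, on the ground “so dissolution doesn't depend on the solid load”.

The flask gives 13.6 % and 14.4 % of saturation; Wednesday's is best, gaining 11 percentage points against 6.2 points, and gives 24.2 %.

    2 starting material → open dimer (k = 0.540 M⁻¹ min⁻¹)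
    solid substrate ⇌ starting material, rate k2*(cs2 - [starting material]) while solid is left; crystals form when [starting material] > cs2 (solubility = 0.0720 M, k = 0.240 min⁻¹)
    starting material → ring (k = 0.0780 min⁻¹)

In this flask, 13.6 % of the charge is [ring] = 0.0134 M. A flask charged with 0.157 M has moved by 5 points, and the carried [ring] puts it at 8.60 %, which is 4.9 points under this flask. At 2.30 min this flask makes starting material 3.59 times faster than it uses it up, and at 6.00 min still 1.34 times faster. At 6.00 min it holds 43.0 % as starting material against 13.6 % as ring.

(The data are calculated from invented constants, noise included.)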